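**Retrosynthetic overview**

1. Ring C (the quinone) is closed last. The target is disconnected to a racemic 4-hydroxy-4-(3-methylbut-1-en-2-yl)cyclobutenone that carries the complete diaryl ether on its 3-oxygen; in the forward sense, thermal 4π opening, 6π closure and Ag2O oxidation run in one flask (Moore–Liebeskind ring expansion).
2. Enabling feature: in ring C the four contiguous carbons O=C–C(OAr)=C(CH3)–C=O have the connectivity and oxidation pattern of a squaric-acid-derived cyclobutenedione. The other two ring carbons, C(iPr)=CH, carry no heteroatom and can come from a 1,1-disubstituted alkene. The aryloxy oxygen on ring C makes one dione carbonyl a vinylogous ester and so steers the alkenyllithium to the other.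
3. Cyclobutenone ⇒ aryl methylsemisquarate + 2-lithio-3-methylbut-1-ene. Aryl semisquarate ⇒ diaryl ether phenol (rings A–O–B) + 3-chloro-4-methylcyclobutenedione (from diisopropyl squarate and MeLi).
4. Diaryl ether phenol ⇒ 4-methoxythymol + the bromoquinone made from it (ipso substitution), then reduction and sterically controlled mono-O-methylation; both partners come from thymol.
5. Ring order: rings A and B are bought (thymol); the four-membered ring is bought (squarate) and consumed; ring C is the only ring made and the last.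

Key step: step 13

Assumption: 2-bromo-3-methylbut-1-ene is taken as a purchasable alkenyl bromide; the cyclobutenone precursor is made and used as the racemate, since its single stereocentre is destroyed in the key step and the target has none.

**Route**

Step 1
Reactants: 1 thymol, 5-methyl-2-(propan-2-yl)phenol
Product: 2 4-bromo-5-methyl-2-(propan-2-yl)phenol
Conditions: NBS (1.0 equiv), MeCN, 0 °C to rt
Reagents that add atoms: N-bromosuccinimide, O=C1CCC(=O)N1Br
Why: Electrophilic aromatic bromination of a phenol with NBS in MeCN goes para to the hydroxyl, and in thymol that position is open and further activated by the ortho methyl group.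

Step 2
Reactants: 2 4-bromo-5-methyl-2-(propan-2-yl)phenol
Product: 3 4-methoxy-5-methyl-2-(propan-2-yl)phenol (4-methoxythymol)
Conditions: NaOMe (5 equiv, in MeOH), CuBr (10 mol %), DMF, 110 °C; then 1 M HCl
Reagents that add atoms: sodium methoxide, [Na+].[O-]C
Why: Copper-catalysed Ullmann-type methoxylation of an aryl bromide, which tolerates a free phenoxide as in the classical bromophenol to methoxyphenol conversions, should replace Br by OMe.

Step 3
Reactants: 3 4-methoxy-5-methyl-2-(propan-2-yl)phenol
Product: 4 2-bromo-4-methoxy-3-methyl-6-(propan-2-yl)phenol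
Conditions: NBS (1.0 equiv), CH2Cl2, −20 to 0 °C
Reagents that add atoms: N-bromosuccinimide, O=C1CCC(=O)N1Br
Why: Electrophilic aromatic bromination is directed by the free hydroxyl to its only open ortho carbon (para is blocked by OMe), while the other ring CH is meta to OH and shielded by the isopropyl group.

Step 4
Reactants: 4 2-bromo-4-methoxy-3-methyl-6-(propan-2-yl)phenol
Product: 5 3-bromo-2-methyl-5-(propan-2-yl)cyclohexa-2,5-diene-1,4-dione
Conditions: PhI(OAc)2 (1.1 equiv), MeCN/H2O 2:1, 0 °C
Reagents that add atoms: water, O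
Why: Hypervalent-iodine oxidative demethylation of a p-methoxyphenol, in which water adds at the methoxy-bearing para carbon and methanol is expelled, gives the p-benzoquinone with the bromine position fixed by step 3.

Step 5
Reactants: 5 3-bromo-2-methyl-5-(propan-2-yl)cyclohexa-2,5-diene-1,4-dione; 3 4-methoxy-5-methyl-2-(propan-2-yl)phenol
Product: 6 3-[4-methoxy-5-methyl-2-(propan-2-yl)phenoxy]-2-methyl-5-(propan-2-yl)cyclohexa-2,5-diene-1,4-dione
Conditions: Cs2CO3 (1.2 equiv), degassed MeCN, 0 °C to rt, Ar
Reagents that add atoms: none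
Why: Addition–elimination (nucleophilic vinylic substitution) of a haloquinone by a phenoxide, as used for 2-aryloxy-3-methyl-1,4-naphthoquinones, is productive only at the brominated carbon because bromide loss is irreversible whereas O-addition at the free ring CH reverts.

Step 6
Reactants: 6 3-[4-methoxy-5-methyl-2-(propan-2-yl)phenoxy]-2-methyl-5-(propan-2-yl)cyclohexa-2,5-diene-1,4-dione
Product: 7 2-[4-methoxy-5-methyl-2-(propan-2-yl)phenoxy]-3-methyl-6-(propan-2-yl)benzene-1,4-diol
Conditions: Na2S2O4 (3 equiv), EtOAc/H2O, rt, Ar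
Reagents that add atoms: none
Why: Dithionite reduction of a quinone to its hydroquinone is selective and leaves the aryl ethers untouched.

Step 7
Reactants: 7 2-[4-methoxy-5-methyl-2-(propan-2-yl)phenoxy]-3-methyl-6-(propan-2-yl)benzene-1,4-diol
Product: 8 4-methoxy-2-[4-methoxy-5-methyl-2-(propan-2-yl)phenoxy]-3-methyl-6-(propan-2-yl)phenol
Conditions: Me2SO4 (1.05 equiv), K2CO3 (1.1 equiv), acetone, rt, Ar
Reagents that add atoms: dimethyl sulfate, COS(=O)(=O)OC
Why: Williamson O-methylation with one equivalent of electrophile should go to the hydroxyl between CH3 and H rather than the one buried between the isopropyl and aryloxy groups, the same steric bias seen when tert-butylhydroquinone is methylated at its unhindered hydroxyl.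

Step 8
Reactants: 9 diisopropyl squarate, 3,4-di(propan-2-yloxy)cyclobut-3-ene-1,2-dione
Product: 11 3-methyl-4-(propan-2-yloxy)cyclobut-3-ene-1,2-dione, via hydroxycyclobutenone 10 (not isolated)
Conditions: MeLi (1.05 equiv), THF, −78 °C; H2O quench; crude, conc. HCl (cat.), CH2Cl2, rt
Reagents that add atoms: methyllithium, [Li]C; water, O
Why: 1,2-Addition of an organolithium to a squarate carbonyl followed by acid-induced ionisation of the tertiary carbinol and hydrolysis of the resulting oxocarbenium ion is the standard route to 3-alkyl-4-alkoxycyclobutenediones; the stereocentre of racemic 10 is lost again.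

Step 9
Reactants: 11 3-methyl-4-(propan-2-yloxy)cyclobut-3-ene-1,2-dione
Product: 12 3-hydroxy-4-methylcyclobut-3-ene-1,2-dione
Conditions: 6 M HCl (aq), THF, 50 °C; evaporate
Reagents that add atoms: water, O
Why: Acid hydrolysis of a vinylogous ester by addition–elimination of water gives the vinylogous acid (methylsemisquaric acid).

Step 10
Reactants: 12 3-hydroxy-4-methylcyclobut-3-ene-1,2-dione
Product: 13 3-chloro-4-methylcyclobut-3-ene-1,2-dione
Conditions: (COCl)2 (1.2 equiv), DMF (cat.), CH2Cl2, 0 °C to rt; used crude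
Reagents that add atoms: oxalyl chloride, O=C(Cl)C(Cl)=O
Why: A vinylogous carboxylic acid is converted into its vinylogous acid chloride under Vilsmeier catalysis, as in the preparation of squaryl dichloride from squaric acid.

Step 11
Reactants: 8 4-methoxy-2-[4-methoxy-5-methyl-2-(propan-2-yl)phenoxy]-3-methyl-6-(propan-2-yl)phenol; 13 3-chloro-4-methylcyclobut-3-ene-1,2-dione
Product: 14 3-{4-methoxy-2-[4-methoxy-5-methyl-2-(propan-2-yl)phenoxy]-3-methyl-6-(propan-2-yl)phenoxy}-4-methylcyclobut-3-ene-1,2-dione
Conditions: NaH (1.05 equiv), THF, 0 °C; then 13 (1.2 equiv), −78 to 0 °C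
Reagents that add atoms: none
Why: Addition–elimination of a phenoxide on a vinylogous acid chloride (O-acylation type) should be fast even for this hindered phenoxide, which has no free ortho or para carbon and so can only react at oxygen.

Step 12
Reactants: 14 3-{4-methoxy-2-[4-methoxy-5-methyl-2-(propan-2-yl)phenoxy]-3-methyl-6-(propan-2-yl)phenoxy}-4-methylcyclobut-3-ene-1,2-dione; 15 2-bromo-3-methylbut-1-ene
Product: 17 racemic 4-hydroxy-3-{4-methoxy-2-[4-methoxy-5-methyl-2-(propan-2-yl)phenoxy]-3-methyl-6-(propan-2-yl)phenoxy}-2-methyl-4-(3-methylbut-1-en-2-yl)cyclobut-2-en-1-one, via alkenyllithium 16 (not isolated)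
Conditions: 15 (1.15 equiv), t-BuLi (2.3 equiv), Et2O, −78 °C; cannulate into 14, THF, −78 °C; AcOH (in THF) quench at −78 °C, pH 7 buffer; used directly
Reagents that add atoms: none
Why: Bromine–lithium exchange followed by 1,2-addition of the alkenyllithium to a cyclobutenedione should occur at the ketone-like carbonyl attached to the aryloxy-bearing carbon, because the other carbonyl is deactivated as a vinylogous ester, as in the Moore–Liebeskind preparation of 4-alkenyl-4-hydroxycyclobutenones; the new carbinol stereocentre is formed racemic and needs no control.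

Step 13
Reactants: 17 racemic 4-hydroxy-3-{4-methoxy-2-[4-methoxy-5-methyl-2-(propan-2-yl)phenoxy]-3-methyl-6-(propan-2-yl)phenoxy}-2-methyl-4-(3-methylbut-1-en-2-yl)cyclobut-2-en-1-one
Product: 21 3-{4-methoxy-2-[4-methoxy-5-methyl-2-(propan-2-yl)phenoxy]-3-methyl-6-(propan-2-yl)phenoxy}-2-methyl-5-(propan-2-yl)cyclohexa-2,5-diene-1,4-dione (target), via dienylketene 18 (not isolated), via cyclohexadienone 19 (not isolated), via hydroquinone 20 (not isolated)
Conditions: degassed p-xylene (0.02 M), 138 °C; cool to rt, then Ag2O (3 equiv), MgSO4, Et2O, rt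
Reagents that add atoms: none
Why: Heating should open the cyclobutenone by conrotatory 4π electrocyclic cleavage of the C1–C4 bond, and the known torquoselectivity (the C4 hydroxyl rotates outward) places the alkenyl group cis to the ketene in 18. Disrotatory 6π electrocyclisation then closes ring C through one new C–C bond between the ketene carbon and the alkene CH2 terminus to give dienone 19, which enolises to hydroquinone 20. Ag2O then dehydrogenates 20 to the quinone without touching the two hydroquinone-diether rings A and B. The closest known reaction type is the Moore–Liebeskind thermal ring expansion of 4-alkenyl-4-hydroxycyclobutenones to hydroquinones and quinones. No stereocentre is created, and the one in 17 is destroyed. The selectivity needed is regiochemical (isopropyl carbon next to the carbonyl flanked by the aryloxy carbon, ring CH next to the carbonyl flanked by the methyl carbon) and is fixed by the connectivity of 17, while capture of the ketene by the aryloxy ring is excluded because both of its ortho carbons are substituted.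

**Compound list**

1 | thymol, 5-methyl-2-(propan-2-yl)phenol | Cc1ccc(C(C)C)c(O)c1 | starting material
2 | 4-bromo-5-methyl-2-(propan-2-yl)phenol | Cc1cc(O)c(C(C)C)cc1Br | intermediate
3 | 4-methoxy-5-methyl-2-(propan-2-yl)phenol | COc1cc(C(C)C)c(O)cc1C | intermediate
4 | 2-bromo-4-methoxy-3-methyl-6-(propan-2-yl)phenol | COc1cc(C(C)C)c(O)c(Br)c1C | intermediate
5 | 3-bromo-2-methyl-5-(propan-2-yl)cyclohexa-2,5-diene-1,4-dione | CC1=C(Br)C(=O)C(C(C)C)=CC1=O | intermediate
6 | 3-[4-methoxy-5-methyl-2-(propan-2-yl)phenoxy]-2-methyl-5-(propan-2-yl)cyclohexa-2,5-diene-1,4-dione | COc1cc(C(C)C)c(OC2=C(C)C(=O)C=C(C(C)C)C2=O)cc1C | intermediate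
7 | 2-[4-methoxy-5-methyl-2-(propan-2-yl)phenoxy]-3-methyl-6-(propan-2-yl)benzene-1,4-diol | COc1cc(C(C)C)c(Oc2c(C)c(O)cc(C(C)C)c2O)cc1C | intermediate
8 | 4-methoxy-2-[4-methoxy-5-methyl-2-(propan-2-yl)phenoxy]-3-methyl-6-(propan-2-yl)phenol | COc1cc(C(C)C)c(Oc2c(C)c(OC)cc(C(C)C)c2O)cc1C | intermediate
9 | diisopropyl squarate, 3,4-di(propan-2-yloxy)cyclobut-3-ene-1,2-dione | CC(C)OC1=C(OC(C)C)C(=O)C1=O | starting material
10 | racemic 4-hydroxy-4-methyl-2,3-di(propan-2-yloxy)cyclobut-2-en-1-one (formed as its lithium alkoxide, not isolated) | CC(C)OC1=C(OC(C)C)C(C)(O)C1=O | intermediate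
11 | 3-methyl-4-(propan-2-yloxy)cyclobut-3-ene-1,2-dione | CC(C)OC1=C(C)C(=O)C1=O | intermediate
12 | 3-hydroxy-4-methylcyclobut-3-ene-1,2-dione | CC1=C(O)C(=O)C1=O | intermediate
13 | 3-chloro-4-methylcyclobut-3-ene-1,2-dione | CC1=C(Cl)C(=O)C1=O | intermediate
14 | 3-{4-methoxy-2-[4-methoxy-5-methyl-2-(propan-2-yl)phenoxy]-3-methyl-6-(propan-2-yl)phenoxy}-4-methylcyclobut-3-ene-1,2-dione | COc1cc(C(C)C)c(Oc2c(C)c(OC)cc(C(C)C)c2OC2=C(C)C(=O)C2=O)cc1C | intermediate
15 | 2-bromo-3-methylbut-1-ene | C=C(Br)C(C)C | starting material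
16 | (3-methylbut-1-en-2-yl)lithium (not isolated) | [Li]C(=C)C(C)C | intermediate
17 | racemic 4-hydroxy-3-{4-methoxy-2-[4-methoxy-5-methyl-2-(propan-2-yl)phenoxy]-3-methyl-6-(propan-2-yl)phenoxy}-2-methyl-4-(3-methylbut-1-en-2-yl)cyclobut-2-en-1-one | COc1cc(C(C)C)c(Oc2c(C)c(OC)cc(C(C)C)c2OC2=C(C)C(=O)C2(O)C(=C)C(C)C)cc1C | intermediate
18 | (Z)-dienylketene from ring opening of 17: 3-aryloxy-4-hydroxy-2-methyl-5-(propan-2-yl)hexa-1,3,5-trien-1-one, aryloxy and hydroxyl cis on the central C=C (not isolated) | COc1cc(C(C)C)c(Oc2c(C)c(OC)cc(C(C)C)c2O/C(C(C)=C=O)=C(\O)C(=C)C(C)C)cc1C | intermediate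
19 | 3-aryloxy-4-hydroxy-2-methyl-5-(propan-2-yl)cyclohexa-2,4-dien-1-one, aryloxy = the phenoxy group of 8 (not isolated) | COc1cc(C(C)C)c(Oc2c(C)c(OC)cc(C(C)C)c2OC2=C(C)C(=O)CC(C(C)C)=C2O)cc1C | intermediate
20 | 2-{4-methoxy-2-[4-methoxy-5-methyl-2-(propan-2-yl)phenoxy]-3-methyl-6-(propan-2-yl)phenoxy}-3-methyl-6-(propan-2-yl)benzene-1,4-diol (not isolated) | COc1cc(C(C)C)c(Oc2c(C)c(OC)cc(C(C)C)c2Oc2c(C)c(O)cc(C(C)C)c2O)cc1C | intermediate
21 | 3-{4-methoxy-2-[4-methoxy-5-methyl-2-(propan-2-yl)phenoxy]-3-methyl-6-(propan-2-yl)phenoxy}-2-methyl-5-(propan-2-yl)cyclohexa-2,5-diene-1,4-dione | COc1cc(C(C)C)c(Oc2c(C)c(OC)cc(C(C)C)c2OC2=C(C)C(=O)C=C(C(C)C)C2=O)cc1C | target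

**Step count and risks**

Total step count: 13. Longest linear sequence: 10 steps (steps 1, 2, 3, 4, 5, 6, 7, 11, 12, 13); the squarate branch (steps 8, 9, 10) joins at step 11.

Steps most likely to fail:

1. Step 12. The alkenyllithium may attack the aryloxy-bearing ring carbon and expel the phenoxide of 8 by addition–elimination, or deprotonate the acidic ring methyl, instead of adding 1,2 to the ketone-like carbonyl. Fallback, setting out from 11 and 16 (made from 15 as in step 12) and coming back to the route at 21: the ring expansion is run in the isopropoxy series and the aryl ether bond is made after ring C exists. Addition of 16 to 11 (THF, −78 °C) should give racemic 4-hydroxy-2-methyl-4-(3-methylbut-1-en-2-yl)-3-(propan-2-yloxy)cyclobut-2-en-1-one F1. Thermolysis in p-xylene at reflux should give 3-methyl-2-(propan-2-yloxy)-6-(propan-2-yl)benzene-1,4-diol F2, which Ag2O oxidises in the same flask to 2-methyl-3-(propan-2-yloxy)-5-(propan-2-yl)cyclohexa-2,5-diene-1,4-dione F3. Hydrolysis of this vinylogous ester (aq. NaOH, then HCl) should give 3-hydroxy-2-methyl-5-(propan-2-yl)cyclohexa-2,5-diene-1,4-dione F4. Oxalyl chloride with catalytic DMF should convert it into 3-chloro-2-methyl-5-(propan-2-yl)cyclohexa-2,5-diene-1,4-dione F5, and F5 with phenol 8 and Cs2CO3 in MeCN (the chemistry of step 5) should give 21.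

2. Step 7. Site selectivity may be lost (methylation at the hindered hydroxyl or at both), and the hydroquinone may be re-oxidised by air under base. Fallback, setting out from 7 and coming back at 8: exhaustive methylation (excess MeI, K2CO3, DMF, Ar) to 1,4-dimethoxy-2-[4-methoxy-5-methyl-2-(propan-2-yl)phenoxy]-3-methyl-6-(propan-2-yl)benzene F6. BCl3 (1 equiv, CH2Cl2, −78 to 0 °C) should then cleave only the methoxy group that is twisted out of plane between the isopropyl group and the aryloxy oxygen, with boron held by the two adjacent oxygens as in the selective cleavage of the central ether of 1,2,3-trimethoxyarenes. This gives 8.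

3. Step 5. Electron transfer between the electron-rich phenoxide and the quinone, C-arylation through the free ortho carbon of 3, or conjugate addition at the free quinone CH may compete with ipso substitution. Fallback, setting out from 4 and 3 and coming back at 8 (steps 4 to 7 are then not needed): benzylation of 4 (BnBr, K2CO3, DMF) to 2-(benzyloxy)-3-bromo-5-methoxy-4-methyl-1-(propan-2-yl)benzene F7. Ullmann diaryl ether coupling of F7 with 3 (CuI, picolinic acid, K3PO4, DMSO, 110 °C; conditions developed for hindered partners) should give 2-(benzyloxy)-5-methoxy-3-[4-methoxy-5-methyl-2-(propan-2-yl)phenoxy]-4-methyl-1-(propan-2-yl)benzene F8. Hydrogenolysis (H2, Pd/C, EtOAc) then gives 8, with the methoxy and hydroxyl positions fixed from the start.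

Further compounds
F1 | step 12 | racemic 4-hydroxy-2-methyl-4-(3-methylbut-1-en-2-yl)-3-(propan-2-yloxy)cyclobut-2-en-1-one | CC(C)OC1=C(C)C(=O)C1(O)C(=C)C(C)C
F2 | step 12 | 3-methyl-2-(propan-2-yloxy)-6-(propan-2-yl)benzene-1,4-diol | CC(C)Oc1c(C)c(O)cc(C(C)C)c1O
F3 | step 12 | 2-methyl-3-(propan-2-yloxy)-5-(propan-2-yl)cyclohexa-2,5-diene-1,4-dione | CC(C)OC1=C(C)C(=O)C=C(C(C)C)C1=O
F4 | step 12 | 3-hydroxy-2-methyl-5-(propan-2-yl)cyclohexa-2,5-diene-1,4-dione | CC1=C(O)C(=O)C(C(C)C)=CC1=O
F5 | step 12 | 3-chloro-2-methyl-5-(propan-2-yl)cyclohexa-2,5-diene-1,4-dione | CC1=C(Cl)C(=O)C(C(C)C)=CC1=O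
F6 | step 7 | 1,4-dimethoxy-2-[4-methoxy-5-methyl-2-(propan-2-yl)phenoxy]-3-methyl-6-(propan-2-yl)benzene | COc1cc(C(C)C)c(Oc2c(C)c(OC)cc(C(C)C)c2OC)cc1C
F7 | step 5 | 2-(benzyloxy)-3-bromo-5-methoxy-4-methyl-1-(propan-2-yl)benzene | COc1cc(C(C)C)c(OCc2ccccc2)c(Br)c1C
F8 | step 5 | 2-(benzyloxy)-5-methoxy-3-[4-methoxy-5-methyl-2-(propan-2-yl)phenoxy]-4-methyl-1-(propan-2-yl)benzene | COc1cc(C(C)C)c(Oc2c(C)c(OC)cc(C(C)C)c2OCc2ccccc2)cc1C
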